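**Plan**

- Cuts: (a) the angelate C–O bond; (b) in the quinone, numbered C1(=O), C2(OMe), C3(Me), C4(=O), C5(H), C6(side chain), the C4–C5 bond, which unravels the ring into a dienylketene and then a 4-hydroxycyclobutenone; (c) the bond from the ring carbinol carbon (future C1) to the diene, giving a cyclobutenedione and a 3-substituted buta-1,3-dien-2-yllithium.
- Enabling feature: the para C1/C4 oxygens with OMe and Me on the adjacent C2/C3 are a squarate in disguise, and the ring CH (C5) next to C6, which carries a 1,1-disubstituted alkene, lets C5=C6 arrive as one vinyl arm of a cross-conjugated dienyl group whose other arm stays as the exocyclic methylidene.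
- The four-membered ring is a temporary ring, absent from the target, that fixes the positions of OMe, Me, H and side chain before it is cleaved in the ring expansion.
- Forward: dimethyl squarate → methylcyclobutenedione; 4-methylpent-3-enoic acid → ynone → (S)-propargylic alcohol → (silylmethyl)allene → 2-bromo-1,3-diene; Li–Br exchange and addition; thermolysis/oxidation builds the only ring; desilylation; angeloylation.
- Stereochemistry: the single stereocentre comes from asymmetric transfer hydrogenation of the ynone and is carried unchanged; the Z ester geometry is bought with angelic acid.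

Key step: step 9

Assumption: dimethyl squarate, 4-methylpent-3-enoic acid, 3-methoxyprop-1-yne and angelic acid are taken as purchasable, and the sense of induction of the Ru catalyst is assigned by analogy with alkynyl methyl ketones (alkyne in the π-site), to be confirmed by Mosher ester analysis.

**Route**

Step 1
Reactants: 1 dimethyl squarate (3,4-dimethoxycyclobut-3-ene-1,2-dione)
Product: 4 3-methoxy-4-methylcyclobut-3-ene-1,2-dione, via lithium alkoxide 2 (not isolated), via tertiary trifluoroacetate 3 (not isolated)
Conditions: MeLi (1.05 equiv), THF, −78 °C; (CF3CO)2O, −78 °C; aq NH4Cl, −78 °C to rt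
Reagents that add atoms: methyllithium, [Li]C; water, O
Why: 1,2-addition of MeLi to one squarate carbonyl, trifluoroacetylation and hydrolytic loss of methanol through the methoxy-stabilised oxocarbenium ion is the standard squarate-to-alkylcyclobutenedione sequence, and no stereocentre is involved.

Step 2
Reactants: 5 4-methylpent-3-enoic acid
Product: 7 N-methoxy-N,4-dimethylpent-3-enamide, via acyl imidazole 6 (not isolated)
Conditions: 1,1'-carbonyldiimidazole, CH2Cl2, 0 °C to rt; then MeNH(OMe)·HCl, rt
Reagents that add atoms: N,O-dimethylhydroxylamine hydrochloride, CNOC.Cl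
Why: Weinreb amide formation through the acyl imidazole runs under nearly neutral conditions, so the β,γ-double bond should not move into conjugation.

Step 3
Reactants: 7 N-methoxy-N,4-dimethylpent-3-enamide; 8 3-methoxyprop-1-yne
Product: 11 1-methoxy-7-methyloct-6-en-2-yn-4-one, via lithium acetylide 9 (not isolated), via tetrahedral lithium chelate 10 (not isolated)
Conditions: 8, n-BuLi, THF, −78 °C; then 7, −78 to −20 °C; cold aq NH4Cl
Reagents that add atoms: none
Why: Weinreb ketone synthesis, in which the acetylide adds once and the chelated tetrahedral intermediate keeps the carbonyl masked until the cold, mildly acidic quench, limiting enolisation and double-bond migration of the skipped enone.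

Step 4
Reactants: 11 1-methoxy-7-methyloct-6-en-2-yn-4-one
Product: 12 (4S)-1-methoxy-7-methyloct-6-en-2-yn-4-ol
Conditions: Ru[(S,S)-TsNCH(Ph)CH(Ph)NH](p-cymene) (1 mol %), i-PrOH, rt
Reagents that add atoms: none
Why: Noyori asymmetric transfer hydrogenation of an alkynyl ketone, in which the alkyne occupies the π-site of the catalyst so that the (S,S)-complex should deliver hydride to the face giving the (S)-carbinol, and the base-free amido complex avoids enolisation.

Step 5
Reactants: 12 (4S)-1-methoxy-7-methyloct-6-en-2-yn-4-ol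
Product: 13 (4S)-7-methyl-3-[(trimethylsilyl)methyl]octa-1,2,6-trien-4-ol
Conditions: Me3SiCH2MgCl (3 equiv), CuBr·SMe2 (10 mol %), THF, −30 °C to rt; aq NH4Cl
Reagents that add atoms: (trimethylsilyl)methylmagnesium chloride, C[Si](C)(C)C[Mg]Cl
Why: copper-catalysed SN2' substitution of a propargylic methyl ether by a Grignard reagent (carbometalation, then β-alkoxide elimination), in which the magnesium alkoxide of the free carbinol directs the new carbon to the alkyne carbon next to the stereocentre and is itself too poor a leaving group to be lost, so the stereocentre is untouched.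

Step 6
Reactants: 13 (4S)-7-methyl-3-[(trimethylsilyl)methyl]octa-1,2,6-trien-4-ol
Product: 14 tert-butyl(dimethyl)({(4S)-7-methyl-3-[(trimethylsilyl)methyl]octa-1,2,6-trien-4-yl}oxy)silane
Conditions: TBSCl, imidazole, DMF, rt
Reagents that add atoms: tert-butyldimethylsilyl chloride, CC(C)(C)[Si](C)(C)Cl
Why: standard silylation of a secondary alcohol under non-acidic conditions that leave the allylsilane intact, giving an ether that should survive t-BuLi and thermolysis and come off with fluoride.

Step 7
Reactants: 14 tert-butyl(dimethyl)({(4S)-7-methyl-3-[(trimethylsilyl)methyl]octa-1,2,6-trien-4-yl}oxy)silane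
Product: 15 {[(4S)-2-bromo-7-methyl-3-methylideneocta-1,6-dien-4-yl]oxy}(tert-butyl)dimethylsilane
Conditions: NBS (1.05 equiv), propylene oxide, CH2Cl2, −78 °C, dark
Reagents that add atoms: N-bromosuccinimide, O=C1CCC(=O)N1Br
Why: SE2' bromodesilylation of an allenylmethylsilane (an allylsilane whose γ-carbon is the central allene carbon), in which the β-silicon effect steers bromine to the central allene carbon and loss of silicon gives the 2-bromo-1,3-diene, while the cold, nucleophile-free medium should spare the trisubstituted alkene.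

Step 8
Reactants: 15 {[(4S)-2-bromo-7-methyl-3-methylideneocta-1,6-dien-4-yl]oxy}(tert-butyl)dimethylsilane; 4 3-methoxy-4-methylcyclobut-3-ene-1,2-dione
Product: 17 4-[(4S)-4-{[tert-butyl(dimethyl)silyl]oxy}-7-methyl-3-methylideneocta-1,6-dien-2-yl]-4-hydroxy-3-methoxy-2-methylcyclobut-2-en-1-one (both epimers at the ring carbinol carbon), via dienyllithium 16 (not isolated)
Conditions: t-BuLi (2.05 equiv), Et2O, −78 °C; then 4, THF, −78 °C; aq NH4Cl at −78 °C
Reagents that add atoms: none
Why: bromine–lithium exchange on a vinyl bromide followed by 1,2-addition to the cyclobutenedione, in which organolithiums attack the ketone-like carbonyl next to the methoxy-bearing carbon and not the vinylogous ester carbonyl, placing methyl next to the future ketene carbon; the new ring stereocentre is uncontrolled and is erased in step 9.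

Step 9
Reactants: 17 4-[(4S)-4-{[tert-butyl(dimethyl)silyl]oxy}-7-methyl-3-methylideneocta-1,6-dien-2-yl]-4-hydroxy-3-methoxy-2-methylcyclobut-2-en-1-one
Product: 21 2-[(3S)-3-{[tert-butyl(dimethyl)silyl]oxy}-6-methylhepta-1,5-dien-2-yl]-6-methoxy-5-methylcyclohexa-2,5-diene-1,4-dione, via dienylketene 18 (not isolated), via cyclohexadienone 19 (not isolated), via hydroquinone 20 (not isolated)
Conditions: degassed toluene (0.02 M), 110 °C, argon; cool to rt, then Ag2O, rt
Reagents that add atoms: none
Why: Heating opens the cyclobutenone by conrotatory 4π-electrocyclic cleavage of the bond between the ring carbonyl carbon and the carbinol carbon, the hydroxyl rotating outward so that the dienyl group lies cis to the ketene in 18; a disrotatory 6π-electrocyclisation then joins the ketene carbon to the terminal CH2 of the vinyl arm attached to the carbinol carbon to give 19, which tautomerises to 20 and is oxidised in the same flask by Ag2O. The closest known reaction type is the Moore-type thermal ring expansion of 4-alkenyl-4-hydroxycyclobutenones to hydroquinones and quinones. The one ring formed, the six-membered quinone carbocycle, is closed in a 6π-electrocyclic mode between the two ends of a triene whose first double bond is the ketene C=C, at the expense of the temporary four-membered ring. No new stereocentre is formed: the ring carbinol centre of 17 is erased and the silyloxy-bearing (S) centre is a spectator under neutral thermal conditions. The selectivity needed is periselectivity and regiochemistry: only the vinyl arm bonded directly to the carbinol carbon is in linear conjugation with the ketene (the second methylidene is cross-conjugated and cannot cyclise), and the placement of OMe, Me, H and side chain round the ring is already fixed by the carbonyl attacked in step 8. Exclusion of oxygen until thermolysis is complete keeps the product at the hydroquinone level, so no quinone dienophile meets unreacted diene.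

Step 10
Reactants: 21 2-[(3S)-3-{[tert-butyl(dimethyl)silyl]oxy}-6-methylhepta-1,5-dien-2-yl]-6-methoxy-5-methylcyclohexa-2,5-diene-1,4-dione
Product: 22 2-[(3S)-3-hydroxy-6-methylhepta-1,5-dien-2-yl]-6-methoxy-5-methylcyclohexa-2,5-diene-1,4-dione
Conditions: HF·pyridine, pyridine, THF, 0 °C to rt
Reagents that add atoms: none
Why: fluoride cleavage of a secondary TBS ether under buffered, non-basic conditions that the methoxyquinone should tolerate, the buffering also guarding against acid-catalysed cyclisation of the prenyl carbinol.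

Step 11
Reactants: 22 2-[(3S)-3-hydroxy-6-methylhepta-1,5-dien-2-yl]-6-methoxy-5-methylcyclohexa-2,5-diene-1,4-dione; 23 angelic acid ((Z)-2-methylbut-2-enoic acid)
Product: 25 (3S)-2-(5-methoxy-4-methyl-3,6-dioxocyclohexa-1,4-dien-1-yl)-6-methylhepta-1,5-dien-3-yl (Z)-2-methylbut-2-enoate, via angelic 2,4,6-trichlorobenzoic anhydride 24 (not isolated)
Conditions: 23, 2,4,6-trichlorobenzoyl chloride, Et3N, toluene, rt; then 22, toluene, 60 °C, no DMAP
Reagents that add atoms: none
Why: Yamaguchi-type esterification through the mixed anhydride, in which omitting a nucleophilic catalyst avoids the addition–elimination that turns angelates into tiglates, so the Z geometry is carried into the ester and the carbinol stereocentre, acylated at oxygen, is retained.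

**Compound list**

1 | dimethyl squarate (3,4-dimethoxycyclobut-3-ene-1,2-dione) | COC1=C(OC)C(=O)C1=O | starting material
2 | lithium 2,3-dimethoxy-1-methyl-4-oxocyclobut-2-en-1-olate | [Li+].[O-]C1(C)C(OC)=C(OC)C1=O | intermediate
3 | 2,3-dimethoxy-1-methyl-4-oxocyclobut-2-en-1-yl trifluoroacetate | CC1(OC(=O)C(F)(F)F)C(OC)=C(OC)C1=O | intermediate
4 | 3-methoxy-4-methylcyclobut-3-ene-1,2-dione | COC1=C(C)C(=O)C1=O | intermediate
5 | 4-methylpent-3-enoic acid | CC(C)=CCC(=O)O | starting material
6 | 1-(1H-imidazol-1-yl)-4-methylpent-3-en-1-one | CC(C)=CCC(=O)n1ccnc1 | intermediate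
7 | N-methoxy-N,4-dimethylpent-3-enamide | CC(C)=CCC(=O)N(C)OC | intermediate
8 | 3-methoxyprop-1-yne | COCC#C | starting material
9 | (3-methoxyprop-1-yn-1-yl)lithium | [Li]C#CCOC | intermediate
10 | lithium 1-methoxy-4-[methoxy(methyl)amino]-7-methyloct-6-en-2-yn-4-olate (tetrahedral chelate) | CON(C)C(O[Li])(CC=C(C)C)C#CCOC | intermediate
11 | 1-methoxy-7-methyloct-6-en-2-yn-4-one | COCC#CC(=O)CC=C(C)C | intermediate
12 | (4S)-1-methoxy-7-methyloct-6-en-2-yn-4-ol | COCC#C[C@H](CC=C(C)C)O | intermediate
13 | (4S)-7-methyl-3-[(trimethylsilyl)methyl]octa-1,2,6-trien-4-ol | C=C=C(C[Si](C)(C)C)[C@H](CC=C(C)C)O | intermediate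
14 | tert-butyl(dimethyl)({(4S)-7-methyl-3-[(trimethylsilyl)methyl]octa-1,2,6-trien-4-yl}oxy)silane | C=C=C(C[Si](C)(C)C)[C@H](CC=C(C)C)O[Si](C)(C)C(C)(C)C | intermediate
15 | {[(4S)-2-bromo-7-methyl-3-methylideneocta-1,6-dien-4-yl]oxy}(tert-butyl)dimethylsilane | C=C(Br)C(=C)[C@H](CC=C(C)C)O[Si](C)(C)C(C)(C)C | intermediate
16 | [(4S)-4-{[tert-butyl(dimethyl)silyl]oxy}-7-methyl-3-methylideneocta-1,6-dien-2-yl]lithium | [Li]C(=C)C(=C)[C@H](CC=C(C)C)O[Si](C)(C)C(C)(C)C | intermediate
17 | 4-[(4S)-4-{[tert-butyl(dimethyl)silyl]oxy}-7-methyl-3-methylideneocta-1,6-dien-2-yl]-4-hydroxy-3-methoxy-2-methylcyclobut-2-en-1-one (both epimers at the ring carbinol carbon) | C=C(C(=C)[C@H](CC=C(C)C)O[Si](C)(C)C(C)(C)C)C1(O)C(OC)=C(C)C1=O | intermediate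
18 | (3Z,7S)-7-{[tert-butyl(dimethyl)silyl]oxy}-4-hydroxy-3-methoxy-2,10-dimethyl-5,6-dimethylideneundeca-1,3,9-trien-1-one (dienylketene) | O=C=C(C)/C(OC)=C(/O)C(=C)C(=C)[C@H](CC=C(C)C)O[Si](C)(C)C(C)(C)C | intermediate
19 | 5-[(3S)-3-{[tert-butyl(dimethyl)silyl]oxy}-6-methylhepta-1,5-dien-2-yl]-4-hydroxy-3-methoxy-2-methylcyclohexa-2,4-dien-1-one | O=C1CC(C(=C)[C@H](CC=C(C)C)O[Si](C)(C)C(C)(C)C)=C(O)C(OC)=C1C | intermediate
20 | 2-[(3S)-3-{[tert-butyl(dimethyl)silyl]oxy}-6-methylhepta-1,5-dien-2-yl]-6-methoxy-5-methylbenzene-1,4-diol | C=C(c1cc(O)c(C)c(OC)c1O)[C@H](CC=C(C)C)O[Si](C)(C)C(C)(C)C | intermediate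
21 | 2-[(3S)-3-{[tert-butyl(dimethyl)silyl]oxy}-6-methylhepta-1,5-dien-2-yl]-6-methoxy-5-methylcyclohexa-2,5-diene-1,4-dione | C=C(C1=CC(=O)C(C)=C(OC)C1=O)[C@H](CC=C(C)C)O[Si](C)(C)C(C)(C)C | intermediate
22 | 2-[(3S)-3-hydroxy-6-methylhepta-1,5-dien-2-yl]-6-methoxy-5-methylcyclohexa-2,5-diene-1,4-dione | C=C(C1=CC(=O)C(C)=C(OC)C1=O)[C@H](CC=C(C)C)O | intermediate
23 | angelic acid ((Z)-2-methylbut-2-enoic acid) | C/C=C(/C)C(=O)O | starting material
24 | (Z)-2-methylbut-2-enoic 2,4,6-trichlorobenzoic anhydride | C/C=C(/C)C(=O)OC(=O)c1c(Cl)cc(Cl)cc1Cl | intermediate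
25 | (3S)-2-(5-methoxy-4-methyl-3,6-dioxocyclohexa-1,4-dien-1-yl)-6-methylhepta-1,5-dien-3-yl (Z)-2-methylbut-2-enoate | C=C(C1=CC(=O)C(C)=C(OC)C1=O)[C@H](CC=C(C)C)OC(=O)/C(C)=C\C | target

**Summary**

Total step count: 11. Longest linear sequence: 10 steps (steps 2 to 11, from 4-methylpent-3-enoic acid); step 1 is the convergent branch.

Steps most likely to fail:

Step 7. Electrophilic bromine may be consumed by the trisubstituted alkene, or the allylsilane may be protodesilylated by adventitious HBr, so that the 2-bromo-1,3-diene does not form cleanly. The fallback sets out from 12 and comes back at 15, and brings the halogen in as nucleophilic bromide instead. Compound 12 is treated with (isopropoxydimethylsilyl)methylmagnesium chloride and CuBr·SMe2 as in step 5 to give (4S)-3-{[dimethyl(propan-2-yloxy)silyl]methyl}-7-methylocta-1,2,6-trien-4-ol F1. Tamao oxidation (H2O2, KF, KHCO3, THF/MeOH) gives (3S)-2-ethenylidene-6-methylhept-5-ene-1,3-diol F2. Acetylation of the primary hydroxyl (AcCl, 2,4,6-collidine, CH2Cl2, −78 °C) gives (3S)-2-ethenylidene-3-hydroxy-6-methylhept-5-en-1-yl acetate F3. Silylation (TBSCl, imidazole, DMF) gives (3S)-3-{[tert-butyl(dimethyl)silyl]oxy}-2-ethenylidene-6-methylhept-5-en-1-yl acetate F4. SN2' displacement of the allenylmethyl acetate by bromide (LiBr, Pd(OAc)2 cat., AcOH, rt) then gives 15.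

Step 11. The hindered allylic alcohol may acylate slowly, and forcing conditions (heat, amine) may degrade the methoxy vinylquinone or isomerise the angelate to the tiglate. The fallback sets out from 17 and comes back at 25, and installs the ester before the quinone exists. Compound 17 is desilylated (HF·pyridine, THF) to 4-hydroxy-4-[(4S)-4-hydroxy-7-methyl-3-methylideneocta-1,6-dien-2-yl]-3-methoxy-2-methylcyclobut-2-en-1-one F5. Its secondary hydroxyl is acylated with mixed anhydride 24, the tertiary ring hydroxyl being too hindered, to give (4S)-2-(1-hydroxy-2-methoxy-3-methyl-4-oxocyclobut-2-en-1-yl)-7-methyl-3-methylideneocta-1,6-dien-4-yl (Z)-2-methylbut-2-enoate F6. Thermolysis as in step 9 gives (3S)-2-(2,5-dihydroxy-3-methoxy-4-methylphenyl)-6-methylhepta-1,5-dien-3-yl (Z)-2-methylbut-2-enoate F7, which Ag2O oxidises to 25.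

Step 8. The lithiodiene 16 may suffer oxygen-to-carbon silyl migration (retro-Brook, through a five-membered transition state), be quenched before it adds, or form incompletely. The fallback sets out from 14 and 4 and comes back at 17, and makes no organolithium. The allenylmethylsilane 14 itself serves as the dienyl nucleophile in a Hosomi–Sakurai-type SE2' addition to 4 (TiCl4, CH2Cl2, −78 °C). Chelation of titanium between the methoxy oxygen and the neighbouring ketone oxygen should direct attack to the same carbonyl. This fallback makes no compound outside the list (F0) and bypasses 15 and 16.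

Further compounds
F1 | step 7 | (4S)-3-{[dimethyl(propan-2-yloxy)silyl]methyl}-7-methylocta-1,2,6-trien-4-ol | C=C=C(C[Si](C)(C)OC(C)C)[C@H](CC=C(C)C)O
F2 | step 7 | (3S)-2-ethenylidene-6-methylhept-5-ene-1,3-diol | C=C=C(CO)[C@H](CC=C(C)C)O
F3 | step 7 | (3S)-2-ethenylidene-3-hydroxy-6-methylhept-5-en-1-yl acetate | C=C=C(COC(C)=O)[C@H](CC=C(C)C)O
F4 | step 7 | (3S)-3-{[tert-butyl(dimethyl)silyl]oxy}-2-ethenylidene-6-methylhept-5-en-1-yl acetate | C=C=C(COC(C)=O)[C@H](CC=C(C)C)O[Si](C)(C)C(C)(C)C
F5 | step 11 | 4-hydroxy-4-[(4S)-4-hydroxy-7-methyl-3-methylideneocta-1,6-dien-2-yl]-3-methoxy-2-methylcyclobut-2-en-1-one | C=C(C(=C)[C@H](CC=C(C)C)O)C1(O)C(OC)=C(C)C1=O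
F6 | step 11 | (4S)-2-(1-hydroxy-2-methoxy-3-methyl-4-oxocyclobut-2-en-1-yl)-7-methyl-3-methylideneocta-1,6-dien-4-yl (Z)-2-methylbut-2-enoate | C=C(C(=C)[C@H](CC=C(C)C)OC(=O)/C(C)=C\C)C1(O)C(OC)=C(C)C1=O
F7 | step 11 | (3S)-2-(2,5-dihydroxy-3-methoxy-4-methylphenyl)-6-methylhepta-1,5-dien-3-yl (Z)-2-methylbut-2-enoate | C=C(c1cc(O)c(C)c(OC)c1O)[C@H](CC=C(C)C)OC(=O)/C(C)=C\C
F0 | step 8 | none | none
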